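# Proposed total synthesis of CNP0309601.0 (34)

## Analysis of the target

CNP0309601.0 (34) is a linear chain of eight benzene rings (A to H) joined only by seven diaryl ether oxygens. It carries twenty-one free phenolic hydroxyls, has no stereocentre and no carbon–carbon bond between rings. Ring A is a 2,4,6-trihydroxyphenoxy cap and ring H a 3,4,5-trihydroxyphenoxy cap. Rings B and D are 3,5-dihydroxy-1,4-dioxygenated units and ring F is a 3,4-dihydroxy-1,5-dioxygenated unit. Rings C, E and G are pentaoxygenated, each with two neighbouring aryloxy carbons, three neighbouring C–OH carbons and a single C–H. The free polyphenol, with its pyrogallol and hydroxyquinol motifs, is sensitive to air and base, so every hydroxyl is carried as a methyl ether and released in the last step. The difficulty lies in regiochemistry and congestion: seven ether bonds must be placed on near-identical, very electron-rich rings, and several of them join carbons or oxygens that are flanked on both sides by oxygen substituents. The strategy rests on ring C. C-1 bears the ring B oxygen and sits next to the only C–H (C-2), C-6 bears the ring D oxygen and sits next to the oxygenated C-5, and C-3 to C-5 are oxygenated. This is the pattern produced when a nucleophile and an electrophile add across the triple bond of 3,4,5-trimethoxybenzyne (16).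

## Retrosynthetic reasoning

**34 to 33.** All twenty-one O–CH3 bonds of the permethylated octamer 33 are cut last. Methyl is chosen because every ring can be bought in methoxylated form and methyl ethers survive fluoride, organolithium, peracid, copper with base and hydrogenolysis. One Lewis-acid ether cleavage then frees all hydroxyls, and the seven diaryl ether bonds, which have no sp3 carbon, are not touched. The forward step has to cleave every methyl ether and keep oxygen away from the product.

**33 to 18 and 32.** The bond between C-6 of ring C and the ring D oxygen is cut. This divides the octamer into a three-ring iodide 18 and a five-ring phenol 32, so the assembly is convergent. The oxygen of 32 has two free ortho positions, so the congestion sits on the electrophile alone. The forward reaction is a copper-catalysed etherification of an aryl iodide flanked by an aryloxy and a methoxy group.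

**18 to 8, 13 and 14.** Two bonds on ring C are cut together: the bond from the ring B oxygen to C-1, and the C-6–I bond. The ring B oxygen is flanked by two methoxy groups and would be a poor partner in a metal-mediated coupling with a substituted ring C halide. It is attached as the nucleophile to aryne 16, released from silyl triflate 13, where crowding at oxygen matters little. The aryl anion left on C-6 takes iodine from nonafluoro-1-iodobutane 14. One operation thus installs the hindered ether and the handle for the ring D oxygen, each on the correct carbon.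

**8 to 3 and 6.** The bond from the ring A oxygen to C-1 of ring B is cut. The ring A phenol 3 is hindered, but the ring B bromide 6 has two free ortho positions, which is the favourable arrangement for a copper coupling. The ring B hydroxyl is masked as a benzyl ether in 6 and 7, so that hydrogenolysis frees it selectively to give 8. Phenol 3 comes from aldehyde 1 by Dakin oxidation, and 6 from 2,6-dimethoxyphenol 4 by para bromination to 5 and benzylation.

**13 to 10 and 9.** The silyl triflate is traced to 3,4,5-trimethoxyphenol 9 through its ortho bromide 10. The silicon is moved from oxygen to carbon by a retro-Brook shift (via 11 and 12), which places silicon on the carbon next to methoxy and the triflate next to C–H.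

**32 to 30, then to 29 and 25.** The free ring D hydroxyl of 32 is traced to the formyl group of 30 (Dakin oxidation), so ring D needs no protecting group. In 30 the bond from the ring F oxygen to C-2 of ring E is cut. This gives an unhindered three-ring phenol 29 and an iodide 25 with one aryloxy neighbour, a routine copper coupling that joins a two-ring and a three-ring piece.

**25 to 22 and 24; 22 to 21 to 19.** The ether between ring D and ring E has four ortho substituents and is the most congested bond of the molecule. It is cut at C-4 of ring D and made by addition–elimination, which tolerates crowding better than a metal coupling. The ring E oxygen of iodophenol 22 attacks the fluorine-bearing carbon of aldehyde 24, whose formyl group activates the substitution and later becomes the ring D hydroxyl. Phenol 22 comes from aldehyde 19 by Dakin oxidation to 21 and iodination ortho to the hydroxyl.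

**29 to 27, then to 23 and 26; 23 to 22 and 13.** The ring F hydroxyl of 29 again comes from a formyl group (27). In 27 the bond from the ring F oxygen to C-1 of ring G is cut, giving aldehyde 26 and iodide 23. Ring H of 23 is put onto the hindered oxygen of 22 by the established two-component addition of a phenol to aryne 16, released a second time from 13. Iodophenol 22 thus serves as the precursor of both ring E and ring G, and triflate 13 as the precursor of both ring C and ring H. In rings E and G the oxygen next to methoxy can come from the phenol oxygen of 22, so known reactions suffice there. The unproven three-component reaction is used once, for ring C.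

## Alternatives that were turned down

**Alternative 1:** Ring A is disconnected last by cutting two C–C bonds of its benzene ring. Three ring carbons come from dimethyl 3-oxoglutarate A3 and three from the aryloxymalonate A2, in which the complete ring B–H heptamer is already bound through the ring B oxygen to the malonate carbon. In the forward step an alkoxide or magnesium alkoxide base would generate the enolate of A3, which is acylated at both alpha carbons by the two ester groups of A2 and aromatises to the phloroglucinol diester A1.
- For it: it is biomimetic, it creates the ring A oxygenation pattern without any coupling at a doubly flanked position, and ring A emerges with free hydroxyls, so three fewer methyl ethers remain to be cleaved.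
- Against it: a double Claisen condensation on a seven-ring substrate is placed at the very end. The alpha C–H of a 2-aryloxymalonate is acidic, so deprotonation and retro-Claisen cleavage compete with acylation. Both ester groups of A1 must then be hydrolysed and decarboxylated on a sensitive polyphenol. The heptamer inside A2 still contains rings C, E and G, so the hard bonds are left unsolved.
- Comparison: for the single bond it addresses, this is arguably more elegant than the four steps that lead to 8. That bond, however, is made in the chosen route by an ordinary copper coupling of 3 with the unhindered bromide 6. The chosen strategy spends its one uncertain step on the bond that no standard method makes well and keeps the assembly convergent.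

**Alternative 2:** The six hydroxyls that lie para to an ether-bearing carbon (one each on rings A, C, E, F, G and H) are traced back to formyl groups. The precursor is the hexa-aldehyde A5. In the forward step a peracid converts the six formyl groups into formates, and methanolysis gives the hexaphenol A4, with six C–O bonds formed and six carbons lost.
- For it: a formyl group activates a para or ortho fluorine towards addition–elimination, so many of the ether bonds of A5 could be made without metal. On this point the alternative is stronger, and the chosen route borrows the idea for rings D and F (steps 12 to 16).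
- Against it: six Baeyer–Villiger oxidations must all go to completion on one molecule with eight electron-rich rings that a peracid can also hydroxylate, and any site that lags gives a mixture that is hard to separate. A formyl group para to C-1 of rings C, E and G does not activate the neighbouring aryloxy carbon (C-6 of rings C and G, C-2 of ring E), which is meta to it, so half of the congested bonds still need another method. A4 keeps fifteen methyl ethers, so the final demethylation is not saved.
- Comparison: the chosen route uses the Dakin oxidation four times, on one aldehyde at a time, where conversion can be followed. It solves the unactivated position of ring C with the aryne.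

**Alternative 3:** Ring G is taken apart into a four-membered ring and an alkyne. The precursor A7 is a 4-hydroxy-2,3-dimethoxycyclobutenone whose carbinol carbon carries an ethynyl group bound to the ring F oxygen of the ring A–F hexamer. On heating, A7 opens to an alkynyl ketene, which closes to a six-membered diradical. Hydrogen transfer then gives the quinone A6, with one new C–C bond and ring G in the quinone oxidation state.
- For it: all five oxygens of ring G are placed without ambiguity, the ether between rings F and G is present from the start, and no halogenated building block with an assumed regiochemistry is needed. On these points it is as strong as the chosen route or stronger.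
- Against it: an aryl alkynyl ether has to be made on a six-ring phenol and added as its acetylide to a cyclobutenedione. After the ring expansion the quinone A6 must be reduced, and the two hydroxyls of the hydroquinone must be told apart. The more hindered one (next to the aryloxy group) has to be arylated by ring H and the less hindered one methylated, which is the reverse of their intrinsic reactivity. The sequence is linear, with ring G built on a six-ring substrate, and ring C is still unsolved.
- Comparison: the aryne delivers the same pentaoxygenated pattern in one step with the two ring positions already differentiated, one as an ether and one as a C–I bond. It does so for ring C in a convergent three-plus-five assembly.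

Key step: step 8

Assumption: aldehydes 24 and 26 are treated as purchasable building blocks, and every hydroxyl of the target is carried as its methyl ether until step 18.

## Route

Step 1
Reactants: 1 2,4,6-trimethoxybenzaldehyde
Product: 3 2,4,6-trimethoxyphenol, via 2,4,6-trimethoxyphenyl formate 2 (not isolated)
Conditions: mCPBA, CH2Cl2, 0 °C → rt; aq NaHCO3 wash; K2CO3 (cat.), MeOH, rt
Reagents that add atoms: mCPBA (3-chloroperoxybenzoic acid), OOC(=O)c1cccc(Cl)c1
Why: Dakin-type Baeyer–Villiger oxidation; the aryl group, enriched by two ortho and one para methoxy groups, migrates to oxygen and the aryl formate is cleaved by base-catalysed methanolysis.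

Step 2
Reactants: 4 2,6-dimethoxyphenol
Product: 5 4-bromo-2,6-dimethoxyphenol
Conditions: NBS (1.0 equiv), CHCl3, −45 °C → rt, dark
Reagents that add atoms: N-bromosuccinimide, O=C1CCC(=O)N1Br
Why: Electrophilic aromatic bromination; both ortho positions of the phenol carry methoxy groups, so the para carbon is attacked, and low temperature with one equivalent limits oxidation to the quinone.

Step 3
Reactants: 5 4-bromo-2,6-dimethoxyphenol
Product: 6 2-(benzyloxy)-5-bromo-1,3-dimethoxybenzene
Conditions: BnBr, K2CO3, DMF, rt → 50 °C
Reagents that add atoms: benzyl bromide, BrCc1ccccc1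
Why: Williamson etherification; benzyl survives copper and base and is later removed by hydrogenolysis without touching methyl or diaryl ethers.

Step 4
Reactants: 3 2,4,6-trimethoxyphenol; 6 2-(benzyloxy)-5-bromo-1,3-dimethoxybenzene
Product: 7 2-[4-(benzyloxy)-3,5-dimethoxyphenoxy]-1,3,5-trimethoxybenzene
Conditions: CuI (10 mol%), picolinic acid (20 mol%), K3PO4, DMSO, 100 °C, Ar
Reagents that add atoms: none
Why: Ullmann-type copper-catalysed diaryl ether synthesis; the hindered partner is the phenol and the bromide has two free ortho positions, the arrangement that the picolinate system handles.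

Step 5
Reactants: 7 2-[4-(benzyloxy)-3,5-dimethoxyphenoxy]-1,3,5-trimethoxybenzene
Product: 8 2,6-dimethoxy-4-(2,4,6-trimethoxyphenoxy)phenol (ring A–B phenol)
Conditions: H2 (1 atm), 10% Pd/C, EtOAc–MeOH, rt
Reagents that add atoms: none
Why: Hydrogenolysis of the benzyl ether; methyl and diaryl ethers are inert and no aryl halide is left in the molecule.

Step 6
Reactants: 9 3,4,5-trimethoxyphenol
Product: 10 2-bromo-3,4,5-trimethoxyphenol
Conditions: NBS (1.0 equiv), CH2Cl2, −78 → 0 °C
Reagents that add atoms: N-bromosuccinimide, O=C1CCC(=O)N1Br
Why: Electrophilic bromination ortho to the hydroxyl; the two ortho positions are equivalent and the para position is occupied, so one equivalent should give the monobromide.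

Step 7
Reactants: 10 2-bromo-3,4,5-trimethoxyphenol
Product: 13 3,4,5-trimethoxy-2-(trimethylsilyl)phenyl trifluoromethanesulfonate, via aryl silyl ether 11 (not isolated), via lithium silylphenoxide 12 (not isolated)
Conditions: HMDS, THF, 70 °C, then evaporate; n-BuLi, THF, −78 °C; Tf2O, −78 °C → rt
Reagents that add atoms: hexamethyldisilazane, C[Si](C)(C)N[Si](C)(C)C; triflic anhydride, O=S(=O)(OS(=O)(=O)C(F)(F)F)C(F)(F)F
Why: Standard entry to ortho-silylaryl triflates: O-silylation, bromine–lithium exchange, 1,3 retro-Brook shift of silicon from oxygen to the lithiated carbon and triflation of the phenoxide. Silicon ends on the carbon next to methoxy and the triflate next to C–H.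

Step 8
Reactants: 8 2,6-dimethoxy-4-(2,4,6-trimethoxyphenoxy)phenol; 13 3,4,5-trimethoxy-2-(trimethylsilyl)phenyl trifluoromethanesulfonate; 14 nonafluoro-1-iodobutane
Product: 18 2-[4-(2-iodo-3,4,5-trimethoxyphenoxy)-3,5-dimethoxyphenoxy]-1,3,5-trimethoxybenzene (ring A–B–C iodide), via caesium phenoxide 15 (not isolated), via 3,4,5-trimethoxybenzyne 16 (not isolated), via aryl caesium 17 (not isolated)
Conditions: CsOH·H2O, MeOH, then PhMe azeotrope and vacuum drying; 13 (1.5 equiv), 14 (4 equiv), CsF (3 equiv), 18-crown-6, THF, 0 °C → rt, dark
Reagents that add atoms: none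
Why: Proposed new method: fluoride removes the silyl group of 13 and triflate departs, releasing aryne 16; the preformed, proton-free caesium phenoxide 15 adds through oxygen to the aryne carbon remote from the flanking methoxy group, and the aryl caesium 17 so formed abstracts iodine from the perfluoroalkyl iodide 14 before it can be protonated. The closest known reaction types are the fluoride-triggered O-arylation of phenols by 3-alkoxyarynes and the three-component amino-iodination and thio-iodination of arynes with perfluoroalkyl iodides; new is the pairing of an aryloxide nucleophile with the iodine-transfer quench. No ring is closed and no stereocentre is formed. The selectivity needed is regiochemical (oxygen on the carbon next to C–H, iodine on the carbon next to methoxy), and the substrate secures it: the C–O dipole of the flanking methoxy group stabilises negative charge developing on the adjacent carbon and distorts the aryne so that the remote carbon is the electrophilic one, and the methoxy group also shields its neighbour. Because addition to an aryne needs no metal and has an early transition state, the two ortho methoxy groups of 15 should slow it little, which is why this hindered oxygen is attached here and not by copper. Exclusion of light and of every O–H source suppresses electron-transfer perfluoroalkylation of the electron-rich phenoxide and protonation of 17.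

Step 9
Reactants: 19 2,3,4-trimethoxybenzaldehyde
Product: 21 2,3,4-trimethoxyphenol, via 2,3,4-trimethoxyphenyl formate 20 (not isolated)
Conditions: mCPBA, CH2Cl2, 0 °C → rt; aq NaHCO3 wash; K2CO3 (cat.), MeOH, rt
Reagents that add atoms: mCPBA (3-chloroperoxybenzoic acid), OOC(=O)c1cccc(Cl)c1
Why: Dakin-type Baeyer–Villiger oxidation; ortho and para methoxy groups make the aryl group the migrating one, and the formate is cleaved by methanolysis.

Step 10
Reactants: 21 2,3,4-trimethoxyphenol
Product: 22 6-iodo-2,3,4-trimethoxyphenol
Conditions: NIS (1.05 equiv), MeCN, 0 °C → rt, dark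
Reagents that add atoms: N-iodosuccinimide, O=C1CCC(=O)N1I
Why: Electrophilic iodination directed by the free hydroxyl, the strongest donor; its para position is blocked, so the only free ortho carbon (C-6, also para to the 3-methoxy group) should be attacked.

Step 11
Reactants: 22 6-iodo-2,3,4-trimethoxyphenol; 13 3,4,5-trimethoxy-2-(trimethylsilyl)phenyl trifluoromethanesulfonate
Product: 23 1-iodo-3,4,5-trimethoxy-2-(3,4,5-trimethoxyphenoxy)benzene (ring G–H iodide)
Conditions: 13 (1.3 equiv), CsF (3 equiv), MeCN, rt
Reagents that add atoms: none
Why: Known fluoride-triggered O-arylation of a phenol by an ortho-silylaryl triflate: CsF releases from 13 the same aryne as in step 8 (16), the phenoxide of 22 adds to the aryne carbon remote from the flanking methoxy group and the aryl anion is protonated by further phenol, giving the 3,4,5-trimethoxyphenyl ether (ring H). No metal is present, so the aryl iodide and the crowding at the phenol oxygen are tolerated.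

Step 12
Reactants: 22 6-iodo-2,3,4-trimethoxyphenol; 24 4-fluoro-3,5-dimethoxybenzaldehyde
Product: 25 4-(6-iodo-2,3,4-trimethoxyphenoxy)-3,5-dimethoxybenzaldehyde (ring D–E iodide)
Conditions: Cs2CO3, DMSO, 120 °C, Ar
Reagents that add atoms: none
Why: Nucleophilic aromatic substitution; the phenoxide adds to the fluorine-bearing carbon para to the formyl group, which stabilises the Meisenheimer intermediate, and fluoride leaves. Addition–elimination at a carbon that carries small fluorine tolerates four ortho substituents better than a metal-mediated coupling, and the C–I bond is inert without metal.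

Step 13
Reactants: 23 1-iodo-3,4,5-trimethoxy-2-(3,4,5-trimethoxyphenoxy)benzene; 26 3-hydroxy-4,5-dimethoxybenzaldehyde
Product: 27 3,4-dimethoxy-5-[3,4,5-trimethoxy-2-(3,4,5-trimethoxyphenoxy)phenoxy]benzaldehyde (ring F–G–H aldehyde)
Conditions: CuI (10 mol%), picolinic acid (20 mol%), K3PO4, DMSO, 100 °C, Ar
Reagents that add atoms: none
Why: Ullmann-type etherification of an aryl iodide with one ortho substituent by a phenol with one ortho methoxy group; the formyl group is meta to the phenol oxygen, lowers its nucleophilicity little and survives the conditions.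

Step 14
Reactants: 27 3,4-dimethoxy-5-[3,4,5-trimethoxy-2-(3,4,5-trimethoxyphenoxy)phenoxy]benzaldehyde
Product: 29 3,4-dimethoxy-5-[3,4,5-trimethoxy-2-(3,4,5-trimethoxyphenoxy)phenoxy]phenol (ring F–G–H phenol), via aryl formate 28 (not isolated)
Conditions: mCPBA (1.2 equiv), CH2Cl2, 0 °C → rt; aq NaHCO3 wash; K2CO3 (cat.), MeOH, rt
Reagents that add atoms: mCPBA (3-chloroperoxybenzoic acid), OOC(=O)c1cccc(Cl)c1
Why: Dakin-type Baeyer–Villiger oxidation; the para methoxy group makes the ring F aryl group migrate, and a small excess of peracid at low temperature spares the other electron-rich rings.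

Step 15
Reactants: 29 3,4-dimethoxy-5-[3,4,5-trimethoxy-2-(3,4,5-trimethoxyphenoxy)phenoxy]phenol; 25 4-(6-iodo-2,3,4-trimethoxyphenoxy)-3,5-dimethoxybenzaldehyde
Product: 30 4-(6-{3,4-dimethoxy-5-[3,4,5-trimethoxy-2-(3,4,5-trimethoxyphenoxy)phenoxy]phenoxy}-2,3,4-trimethoxyphenoxy)-3,5-dimethoxybenzaldehyde (ring D–H pentamer aldehyde)
Conditions: CuI (20 mol%), picolinic acid (40 mol%), K3PO4, DMSO, 110 °C, Ar
Reagents that add atoms: none
Why: Ullmann-type etherification; the phenol oxygen of 29 has two free ortho positions and the iodide of 25 has one free ortho position, so only one side of the new bond is crowded.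

Step 16
Reactants: 30 ring D–H pentamer aldehyde
Product: 32 4-(6-{3,4-dimethoxy-5-[3,4,5-trimethoxy-2-(3,4,5-trimethoxyphenoxy)phenoxy]phenoxy}-2,3,4-trimethoxyphenoxy)-3,5-dimethoxyphenol (ring D–H pentamer phenol), via aryl formate 31 (not isolated)
Conditions: mCPBA (1.2 equiv), CH2Cl2, 0 °C → rt; aq NaHCO3 wash; K2CO3 (cat.), MeOH, rt
Reagents that add atoms: mCPBA (3-chloroperoxybenzoic acid), OOC(=O)c1cccc(Cl)c1
Why: Dakin-type Baeyer–Villiger oxidation of a 4-aryloxy-3,5-dimethoxybenzaldehyde; the para aryloxy group promotes aryl migration, and methanolysis frees the ring D hydroxyl without any protecting-group step.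

Step 17
Reactants: 18 ring A–B–C iodide; 32 ring D–H pentamer phenol
Product: 33 henicosa-O-methyl ether of CNP0309601.0 (permethylated ring A–H octamer)
Conditions: CuI (30 mol%), 2,2,6,6-tetramethylheptane-3,5-dione (60 mol%), Cs2CO3, NMP, 120 °C, Ar
Reagents that add atoms: none
Why: Ullmann-type etherification; the phenol of 32 is unhindered and electron-rich, and the iodide of 18, though flanked by an aryloxy and a methoxy group, is the more reactive halide, used with a diketonate ligand suited to congested, electron-rich aryl halides.

Step 18
Reactants: 33 henicosa-O-methyl ether of CNP0309601.0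
Product: 34 CNP0309601.0
Conditions: BBr3 (excess), CH2Cl2, −78 °C → rt, Ar; MeOH, then degassed H2O
Reagents that add atoms: none
Why: Lewis-acid cleavage of aryl methyl ethers; bromide attacks the methyl carbon of each boron-complexed ether, and the diaryl ether bonds, which offer no sp3 carbon, are not cleaved.

## Compound list

1 | 2,4,6-trimethoxybenzaldehyde | COc1cc(OC)c(C=O)c(OC)c1 | starting material
2 | 2,4,6-trimethoxyphenyl formate | COc1cc(OC)c(OC=O)c(OC)c1 | intermediate
3 | 2,4,6-trimethoxyphenol | COc1cc(OC)c(O)c(OC)c1 | intermediate
4 | 2,6-dimethoxyphenol | COc1cccc(OC)c1O | starting material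
5 | 4-bromo-2,6-dimethoxyphenol | COc1cc(Br)cc(OC)c1O | intermediate
6 | 2-(benzyloxy)-5-bromo-1,3-dimethoxybenzene | COc1cc(Br)cc(OC)c1OCc1ccccc1 | intermediate
7 | 2-[4-(benzyloxy)-3,5-dimethoxyphenoxy]-1,3,5-trimethoxybenzene | COc1cc(OC)c(Oc2cc(OC)c(OCc3ccccc3)c(OC)c2)c(OC)c1 | intermediate
8 | 2,6-dimethoxy-4-(2,4,6-trimethoxyphenoxy)phenol (ring A–B phenol) | COc1cc(OC)c(Oc2cc(OC)c(O)c(OC)c2)c(OC)c1 | intermediate
9 | 3,4,5-trimethoxyphenol | COc1cc(O)cc(OC)c1OC | starting material
10 | 2-bromo-3,4,5-trimethoxyphenol | COc1cc(O)c(Br)c(OC)c1OC | intermediate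
11 | (2-bromo-3,4,5-trimethoxyphenoxy)trimethylsilane (aryl silyl ether) | COc1cc(O[Si](C)(C)C)c(Br)c(OC)c1OC | intermediate
12 | lithium 3,4,5-trimethoxy-2-(trimethylsilyl)phenoxide (lithium silylphenoxide) | [Li+].COc1cc([O-])c([Si](C)(C)C)c(OC)c1OC | intermediate
13 | 3,4,5-trimethoxy-2-(trimethylsilyl)phenyl trifluoromethanesulfonate | COc1cc(OS(=O)(=O)C(F)(F)F)c([Si](C)(C)C)c(OC)c1OC | intermediate
14 | nonafluoro-1-iodobutane | FC(F)(F)C(F)(F)C(F)(F)C(F)(F)I | starting material
15 | caesium 2,6-dimethoxy-4-(2,4,6-trimethoxyphenoxy)phenoxide (caesium phenoxide) | [Cs+].COc1cc(OC)c(Oc2cc(OC)c([O-])c(OC)c2)c(OC)c1 | intermediate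
16 | 3,4,5-trimethoxybenzyne (1,2-didehydro-3,4,5-trimethoxybenzene) | COC1=CC#CC(OC)=C1OC | intermediate
17 | caesium 2-[2,6-dimethoxy-4-(2,4,6-trimethoxyphenoxy)phenoxy]-4,5,6-trimethoxybenzen-1-ide (aryl caesium) | [Cs+].COc1cc(OC)c(Oc2cc(OC)c(Oc3cc(OC)c(OC)c(OC)[c-]3)c(OC)c2)c(OC)c1 | intermediate
18 | 2-[4-(2-iodo-3,4,5-trimethoxyphenoxy)-3,5-dimethoxyphenoxy]-1,3,5-trimethoxybenzene (ring A–B–C iodide) | COc1cc(OC)c(Oc2cc(OC)c(Oc3cc(OC)c(OC)c(OC)c3I)c(OC)c2)c(OC)c1 | intermediate
19 | 2,3,4-trimethoxybenzaldehyde | COc1ccc(C=O)c(OC)c1OC | starting material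
20 | 2,3,4-trimethoxyphenyl formate | COc1ccc(OC=O)c(OC)c1OC | intermediate
21 | 2,3,4-trimethoxyphenol | COc1ccc(O)c(OC)c1OC | intermediate
22 | 6-iodo-2,3,4-trimethoxyphenol | COc1cc(I)c(O)c(OC)c1OC | intermediate
23 | 1-iodo-3,4,5-trimethoxy-2-(3,4,5-trimethoxyphenoxy)benzene (ring G–H iodide) | COc1cc(Oc2c(I)cc(OC)c(OC)c2OC)cc(OC)c1OC | intermediate
24 | 4-fluoro-3,5-dimethoxybenzaldehyde | COc1cc(C=O)cc(OC)c1F | starting material
25 | 4-(6-iodo-2,3,4-trimethoxyphenoxy)-3,5-dimethoxybenzaldehyde (ring D–E iodide) | COc1cc(C=O)cc(OC)c1Oc1c(I)cc(OC)c(OC)c1OC | intermediate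
26 | 3-hydroxy-4,5-dimethoxybenzaldehyde | COc1cc(C=O)cc(O)c1OC | starting material
27 | 3,4-dimethoxy-5-[3,4,5-trimethoxy-2-(3,4,5-trimethoxyphenoxy)phenoxy]benzaldehyde (ring F–G–H aldehyde) | COc1cc(C=O)cc(Oc2cc(OC)c(OC)c(OC)c2Oc2cc(OC)c(OC)c(OC)c2)c1OC | intermediate
28 | 3,4-dimethoxy-5-[3,4,5-trimethoxy-2-(3,4,5-trimethoxyphenoxy)phenoxy]phenyl formate | COc1cc(OC=O)cc(Oc2cc(OC)c(OC)c(OC)c2Oc2cc(OC)c(OC)c(OC)c2)c1OC | intermediate
29 | 3,4-dimethoxy-5-[3,4,5-trimethoxy-2-(3,4,5-trimethoxyphenoxy)phenoxy]phenol (ring F–G–H phenol) | COc1cc(O)cc(Oc2cc(OC)c(OC)c(OC)c2Oc2cc(OC)c(OC)c(OC)c2)c1OC | intermediate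
30 | 4-(6-{3,4-dimethoxy-5-[3,4,5-trimethoxy-2-(3,4,5-trimethoxyphenoxy)phenoxy]phenoxy}-2,3,4-trimethoxyphenoxy)-3,5-dimethoxybenzaldehyde (ring D–H pentamer aldehyde) | COc1cc(C=O)cc(OC)c1Oc1c(Oc2cc(OC)c(OC)c(Oc3cc(OC)c(OC)c(OC)c3Oc3cc(OC)c(OC)c(OC)c3)c2)cc(OC)c(OC)c1OC | intermediate
31 | 4-(6-{3,4-dimethoxy-5-[3,4,5-trimethoxy-2-(3,4,5-trimethoxyphenoxy)phenoxy]phenoxy}-2,3,4-trimethoxyphenoxy)-3,5-dimethoxyphenyl formate | COc1cc(OC=O)cc(OC)c1Oc1c(Oc2cc(OC)c(OC)c(Oc3cc(OC)c(OC)c(OC)c3Oc3cc(OC)c(OC)c(OC)c3)c2)cc(OC)c(OC)c1OC | intermediate
32 | 4-(6-{3,4-dimethoxy-5-[3,4,5-trimethoxy-2-(3,4,5-trimethoxyphenoxy)phenoxy]phenoxy}-2,3,4-trimethoxyphenoxy)-3,5-dimethoxyphenol (ring D–H pentamer phenol) | COc1cc(O)cc(OC)c1Oc1c(Oc2cc(OC)c(OC)c(Oc3cc(OC)c(OC)c(OC)c3Oc3cc(OC)c(OC)c(OC)c3)c2)cc(OC)c(OC)c1OC | intermediate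
33 | henicosa-O-methyl ether of CNP0309601.0 (permethylated ring A–H octamer) | COc1cc(OC)c(Oc2cc(OC)c(Oc3cc(OC)c(OC)c(OC)c3Oc3cc(OC)c(Oc4c(Oc5cc(OC)c(OC)c(Oc6cc(OC)c(OC)c(OC)c6Oc6cc(OC)c(OC)c(OC)c6)c5)cc(OC)c(OC)c4OC)c(OC)c3)c(OC)c2)c(OC)c1 | intermediate
34 | CNP0309601.0 | Oc1cc(O)c(Oc2cc(O)c(Oc3cc(O)c(O)c(O)c3Oc3cc(O)c(Oc4c(Oc5cc(O)c(O)c(Oc6cc(O)c(O)c(O)c6Oc6cc(O)c(O)c(O)c6)c5)cc(O)c(O)c4O)c(O)c3)c(O)c2)c(O)c1 | target

## Step count and least certain steps

Total step count: 18 steps. Longest linear sequence: 9 steps (19 → 21 → 22 → 23 → 27 → 29 → 30 → 32 → 33 → 34; the path from 9 through 13 is equally long).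

**Step 8 (key step, carries the label).** The aryl caesium 17 may be protonated before iodine transfer, which would give the iodine-free diaryl ether. Electron transfer from the electron-rich phenoxide to 14 may lead to perfluoroalkylation, and slow capture of the aryne may let it oligomerise. The fallback uses known chemistry only and sets out from 8. Purchased 5-iodo-1,2,3-trimethoxybenzene F1 is brominated with NBS at its only free type of position to give 2-bromo-1-iodo-3,4,5-trimethoxybenzene F2. Phenol 8 is coupled with F2 under the conditions of step 4; copper should react at the C–I bond, which has a free ortho position, and leave the flanked C–Br bond. This gives 2-[4-(2-bromo-3,4,5-trimethoxyphenoxy)-3,5-dimethoxyphenoxy]-1,3,5-trimethoxybenzene F3, the bromide analogue of 18. F3 is coupled with 32 under the conditions of step 17 at higher temperature and copper loading, and the route is rejoined at 33.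

**Step 12.** The addition of the doubly ortho-substituted phenoxide to a carbon flanked by two methoxy groups, activated by a single formyl group, may be too slow. Base-induced degradation of the aldehyde at 120 °C could then take over. The fallback sets out from 29 and builds ring E from the aryne. The caesium phenoxide of 29 is submitted to the conditions of step 8 with 13 and 14 to give 1-[3,4-dimethoxy-5-(3,4,5-trimethoxy-2-(3,4,5-trimethoxyphenoxy)phenoxy)phenoxy]-2-iodo-3,4,5-trimethoxybenzene F4. F4 is coupled with 4-hydroxy-3,5-dimethoxybenzaldehyde (syringaldehyde) F5 under the copper conditions of step 17, and the route is rejoined at 30. This fallback changes both the bond-forming mode and the order of assembly. It depends on step 8 having been validated, and its copper coupling is itself congested.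

**Step 17.** Oxidative addition of copper to the doubly ortho-substituted, electron-rich iodide may be slow. Loss of iodine from 18 by reduction and oxidative decay of the phenoxide of 32 could then compete. The fallback reverses the roles of the two fragments and sets out from 18 and 32. Iodide 18 is converted by iodine–magnesium exchange (i-PrMgCl·LiCl), borylation with B(OMe)3 and oxidation (H2O2, NaOH) into 2-[2,6-dimethoxy-4-(2,4,6-trimethoxyphenoxy)phenoxy]-4,5,6-trimethoxyphenol F6. Phenol 32 is converted with Tf2O and pyridine into its aryl triflate F7. F6 and F7 are joined by palladium-catalysed C–O coupling (Pd(OAc)2, t-BuXPhos, K3PO4, toluene, 100 °C), in which the hindered partner is the phenol and the triflate has two free ortho positions. The route is rejoined at 33.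

**Step 18.** Cleavage of twenty-one methyl ethers may stop short and leave partially methylated material. The free polyphenol may also oxidise in air during isolation. The fallback sets out from 33. After the BBr3 treatment and methanol quench the crude product is acetylated at once (Ac2O, pyridine) to the henicosaacetate of CNP0309601.0 F8, which is stable and can be purified on silica. Deacetylation with catalytic NaOMe in degassed MeOH then gives 34.

**Step 10.** Iodination may occur in part at C-5, which is ortho and para to methoxy groups, and the electron-rich phenol may be oxidised to a quinone. The fallback sets out from 21 and fixes the position by directed metalation. Phenol 21 is converted with diethylcarbamoyl chloride and NaH into 2,3,4-trimethoxyphenyl diethylcarbamate F9. Lithiation with s-BuLi and TMEDA at −78 °C occurs at the only free position ortho to the carbamate, and I2 gives 6-iodo-2,3,4-trimethoxyphenyl diethylcarbamate F10. Hydrolysis with NaOH in EtOH returns 22.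

## Further compounds

F1 | step 8 | 5-iodo-1,2,3-trimethoxybenzene | COc1cc(I)cc(OC)c1OC
F2 | step 8 | 2-bromo-1-iodo-3,4,5-trimethoxybenzene | COc1cc(I)c(Br)c(OC)c1OC
F3 | step 8 | 2-[4-(2-bromo-3,4,5-trimethoxyphenoxy)-3,5-dimethoxyphenoxy]-1,3,5-trimethoxybenzene | COc1cc(OC)c(Oc2cc(OC)c(Oc3cc(OC)c(OC)c(OC)c3Br)c(OC)c2)c(OC)c1
F4 | step 12 | 1-[3,4-dimethoxy-5-(3,4,5-trimethoxy-2-(3,4,5-trimethoxyphenoxy)phenoxy)phenoxy]-2-iodo-3,4,5-trimethoxybenzene | COc1cc(Oc2cc(OC)c(OC)c(Oc3cc(OC)c(OC)c(OC)c3Oc3cc(OC)c(OC)c(OC)c3)c2)c(I)c(OC)c1OC
F5 | step 12 | 4-hydroxy-3,5-dimethoxybenzaldehyde (syringaldehyde) | COc1cc(C=O)cc(OC)c1O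
F6 | step 17 | 2-[2,6-dimethoxy-4-(2,4,6-trimethoxyphenoxy)phenoxy]-4,5,6-trimethoxyphenol | COc1cc(OC)c(Oc2cc(OC)c(Oc3cc(OC)c(OC)c(OC)c3O)c(OC)c2)c(OC)c1
F7 | step 17 | 4-(6-{3,4-dimethoxy-5-[3,4,5-trimethoxy-2-(3,4,5-trimethoxyphenoxy)phenoxy]phenoxy}-2,3,4-trimethoxyphenoxy)-3,5-dimethoxyphenyl trifluoromethanesulfonate | COc1cc(OS(=O)(=O)C(F)(F)F)cc(OC)c1Oc1c(Oc2cc(OC)c(OC)c(Oc3cc(OC)c(OC)c(OC)c3Oc3cc(OC)c(OC)c(OC)c3)c2)cc(OC)c(OC)c1OC
F8 | step 18 | henicosaacetate of CNP0309601.0 | CC(=O)Oc1cc(OC(C)=O)c(Oc2cc(OC(C)=O)c(Oc3cc(OC(C)=O)c(OC(C)=O)c(OC(C)=O)c3Oc3cc(OC(C)=O)c(Oc4c(Oc5cc(OC(C)=O)c(OC(C)=O)c(Oc6cc(OC(C)=O)c(OC(C)=O)c(OC(C)=O)c6Oc6cc(OC(C)=O)c(OC(C)=O)c(OC(C)=O)c6)c5)cc(OC(C)=O)c(OC(C)=O)c4OC(C)=O)c(OC(C)=O)c3)c(OC(C)=O)c2)c(OC(C)=O)c1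
F9 | step 10 | 2,3,4-trimethoxyphenyl diethylcarbamate | CCN(CC)C(=O)Oc1ccc(OC)c(OC)c1OC
F10 | step 10 | 6-iodo-2,3,4-trimethoxyphenyl diethylcarbamate | CCN(CC)C(=O)Oc1c(I)cc(OC)c(OC)c1OC
A1 | alternative 1 | octamer with ring A as dimethyl 2,4,6-trihydroxy-5-aryloxybenzene-1,3-dicarboxylate | COC(=O)c1c(O)c(C(=O)OC)c(O)c(Oc2cc(OC)c(Oc3cc(OC)c(OC)c(OC)c3Oc3cc(OC)c(Oc4c(Oc5cc(OC)c(OC)c(Oc6cc(OC)c(OC)c(OC)c6Oc6cc(OC)c(OC)c(OC)c6)c5)cc(OC)c(OC)c4OC)c(OC)c3)c(OC)c2)c1O
A2 | alternative 1 | dimethyl 2-aryloxymalonate of the permethylated ring B–H heptamer | COC(=O)C(Oc2cc(OC)c(Oc3cc(OC)c(OC)c(OC)c3Oc3cc(OC)c(Oc4c(Oc5cc(OC)c(OC)c(Oc6cc(OC)c(OC)c(OC)c6Oc6cc(OC)c(OC)c(OC)c6)c5)cc(OC)c(OC)c4OC)c(OC)c3)c(OC)c2)C(=O)OC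
A3 | alternative 1 | dimethyl 3-oxoglutarate | COC(=O)CC(=O)CC(=O)OC
A4 | alternative 2 | octamer hexaphenol pentadecamethyl ether | Oc1cc(OC)c(Oc2cc(OC)c(Oc3cc(OC)c(O)c(OC)c3Oc3cc(OC)c(Oc4c(Oc5cc(OC)c(O)c(Oc6cc(OC)c(O)c(OC)c6Oc6cc(OC)c(O)c(OC)c6)c5)cc(O)c(OC)c4OC)c(OC)c3)c(OC)c2)c(OC)c1
A5 | alternative 2 | octamer hexa-aldehyde pentadecamethyl ether | O=Cc1cc(OC)c(Oc2cc(OC)c(Oc3cc(OC)c(C=O)c(OC)c3Oc3cc(OC)c(Oc4c(Oc5cc(OC)c(C=O)c(Oc6cc(OC)c(C=O)c(OC)c6Oc6cc(OC)c(C=O)c(OC)c6)c5)cc(C=O)c(OC)c4OC)c(OC)c3)c(OC)c2)c(OC)c1
A6 | alternative 3 | ring A–F hexamer ether of 5-hydroxy-2,3-dimethoxy-1,4-benzoquinone | COc1cc(OC)c(Oc2cc(OC)c(Oc3cc(OC)c(OC)c(OC)c3Oc3cc(OC)c(Oc4c(Oc5cc(OC)c(OC)c(OC6=CC(=O)C(OC)=C(OC)C6=O)c5)cc(OC)c(OC)c4OC)c(OC)c3)c(OC)c2)c(OC)c1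
A7 | alternative 3 | ring A–F hexamer 2-(1-hydroxy-2,3-dimethoxy-4-oxocyclobut-2-en-1-yl)ethynyl ether | COc1cc(OC)c(Oc2cc(OC)c(Oc3cc(OC)c(OC)c(OC)c3Oc3cc(OC)c(Oc4c(Oc5cc(OC)c(OC)c(OC#CC6(O)C(OC)=C(OC)C6=O)c5)cc(OC)c(OC)c4OC)c(OC)c3)c(OC)c2)c(OC)c1
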